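The plan rests on cutting C8–C9 in ring A, the ten-membered carbocycle C1–C10. The ring-trans C8/C9 diol, lying between lactone carbon C7 (ring B) and olefinic carbon C10, is what a reductive coupling of two aldehydes leaves behind. Low-valent titanium joins the C8 aldehyde and the C9 enal of an open-chain lactone dialdehyde. This one operation forms C8–C9, closes ring A and sets both carbinol centres. The precursor already holds C6 and C7 (Evans aldol), both ring-cis olefins and C14 as a silyl ether. Afterwards come lactone methylenation, O8/O9 differentiation through a 9,14-silylene, oxidation of C14 and two acylations.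

Key step: step 13

Numbering: germacranolide numbers are used throughout. Ring A is C1–C10, ring B is O–C6–C7–C11–C12, C13 sits on C11, C14 on C10 and C15 on C4.

Assumption: the SMILES is read literally. The O8 acyl group is then (2S,3R)-2,3-dimethyloxirane-2-carboxylate, the epoxide of the E acid (tiglic acid), and the O9 acyl group is syn-(2R,3S)-3-hydroxy-2-methylbutanoate. C3 is cis to C6 across C4=C5 and C9 is cis to C2 across C1=C10. R/S and E/Z letters of intermediates change with substituent priorities while the geometry stays the same.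

Design of the precursor:
- C8 and C9 travel as primary alcohols and become aldehydes together, one step before the coupling.
- The ester reduction at C9 is finished in fragment B, before ring B is present.
- C14 carries TIPS, so the TES group on O8 can be removed selectively.

Fragment A (C4–C8, C11, C12, C15)

Step 1
Reactants: 1 but-2-yn-1-ol
Product: 3 (2Z)-3-iodobut-2-en-1-ol, via cyclic alkenylalanate 2 (not isolated)
Conditions: NaAlH2(OCH2CH2OMe)2 (Red-Al), THF, 0 °C to rt; then I2, −78 to 0 °C
Reagents that add atoms: iodine, II; NaAlH2(OCH2CH2OMe)2, [Na+].[AlH2-](OCCOC)OCCOC (aluminium stays only in intermediate 2)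
Why: Hydroxyl-directed trans-hydroalumination of a propargylic alcohol puts aluminium on the distal alkyne carbon inside a five-membered alanate, and iodinolysis with retention should give only the Z-iodide, which fixes the C4=C5 geometry (iodine, later C3, cis to C6).

Step 2
Reactants: 3 (2Z)-3-iodobut-2-en-1-ol
Product: 4 (2Z)-3-iodobut-2-enal
Conditions: MnO2, CH2Cl2, rt, dark
Reagents that add atoms: none
Why: Heterogeneous allylic alcohol oxidation with MnO2 is neutral, so the Z-β-iodoenal should form without E/Z isomerisation if it is kept dark and used at once.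

Step 3
Reactants: 5 (4S)-4-benzyl-1,3-oxazolidin-2-one; 6 methyl 4-chloro-4-oxobutanoate
Product: 8 methyl 4-[(4S)-4-benzyl-2-oxo-1,3-oxazolidin-3-yl]-4-oxobutanoate, via lithium oxazolidinide 7 (not isolated)
Conditions: n-BuLi, THF, −78 °C; then 6, −78 to 0 °C
Reagents that add atoms: n-butyllithium, [Li]CCCC (lithium stays only in intermediate 7)
Why: N-acylation of a lithiated oxazolidinone, in which the acid chloride end of 6 is far more electrophilic than its methyl ester, so only the imide should form.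

Step 4
Reactants: 8 methyl 4-[(4S)-4-benzyl-2-oxo-1,3-oxazolidin-3-yl]-4-oxobutanoate; 4 (2Z)-3-iodobut-2-enal
Product: 11 (4S)-4-benzyl-3-{[(2S,3S)-2-[(1Z)-2-iodoprop-1-en-1-yl]-5-oxooxolan-3-yl]carbonyl}-1,3-oxazolidin-2-one, via boron enolate 9 (not isolated), via aldol hydroxy ester 10 (not isolated)
Conditions: Bu2BOTf, Et3N, CH2Cl2, 0 °C; 4, −78 to 0 °C; H2O2, MeOH, pH 7 buffer; then PPTS (cat.), CH2Cl2, rt
Reagents that add atoms: dibutylboryl triflate, CCCCB(CCCC)OS(=O)(=O)C(F)(F)F (boron stays only in intermediate 9)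
Why: Evans syn aldol reaction: soft enolisation touches only the imide-activated CH2 (C7), the Z-boron enolate reacts through a Zimmerman–Traxler chair on the face remote from the benzyl group and sets C7 and C6 together, and acid-catalysed lactonisation of the syn γ-hydroxy ester then closes ring B with H6/H7 trans.

Step 5
Reactants: 11 lactone imide
Product: 12 (4R,5S)-4-(hydroxymethyl)-5-[(1Z)-2-iodoprop-1-en-1-yl]oxolan-2-one
Conditions: NaBH4, THF/H2O (4:1), 0 °C
Reagents that add atoms: none
Why: Chemoselective borohydride reduction of an N-acyloxazolidinone: the exocyclic imide carbonyl (C8) is much more electrophilic than the γ-lactone, so C8 should go to the primary alcohol with release of the auxiliary and no spatial change at C7.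

Step 6
Reactants: 12 hydroxymethyl lactone
Product: 13 (4R,5S)-5-[(1Z)-2-iodoprop-1-en-1-yl]-4-{[(triethylsilyl)oxy]methyl}oxolan-2-one
Conditions: Et3SiCl, imidazole, CH2Cl2, 0 °C
Reagents that add atoms: chlorotriethylsilane, CC[Si](Cl)(CC)CC
Why: Silylation of the primary alcohol blocks migration of the lactone acyl group from O6 to O8 (translactonisation) under the basic coupling conditions of step 10.

Fragment B (C1–C3, C9, C10, C14)

Step 7
Reactants: 14 methyl 2-[bis(2,2,2-trifluoroethoxy)phosphoryl]acetate; 15 (triisopropylsiloxy)methyl chloride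
Product: 17 methyl 2-[bis(2,2,2-trifluoroethoxy)phosphoryl]-3-[(triisopropylsilyl)oxy]propanoate (racemic), via sodium phosphonate 16 (not isolated)
Conditions: NaH, THF, 0 °C; then 15, 0 °C to rt
Reagents that add atoms: sodium hydride, [Na+].[H-] (sodium stays only in intermediate 16)
Why: C-alkylation of a stabilised phosphonoacetate anion with a reactive α-chloro ether (malonate-type alkylation) brings in C14 already as its TIPS ether, and the new centre is racemic and is lost in step 8.

Step 8
Reactants: 17 silyloxymethyl phosphonate; 18 acrolein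
Product: 20 methyl (2Z)-2-{[(triisopropylsilyl)oxy]methyl}penta-2,4-dienoate, via potassium phosphonate 19 (not isolated)
Conditions: KN(SiMe3)2, 18-crown-6, THF, −78 °C; then 18, −78 °C
Reagents that add atoms: potassium bis(trimethylsilyl)amide, [K+].C[Si](C)(C)[N-][Si](C)(C)C (potassium stays only in intermediate 19)
Why: Still–Gennari olefination: the electron-poor bis(trifluoroethyl) phosphonate with a dissociated potassium counter-ion makes the kinetic adduct collapse irreversibly, so the ester (C9) should end cis to the C2 chain and C14 trans to it.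

Step 9
Reactants: 20 Z-dienoate
Product: 21 (2E)-2-{[(triisopropylsilyl)oxy]methyl}penta-2,4-dien-1-ol (CH2OH cis to the vinyl group)
Conditions: iBu2AlH (2.2 equiv), CH2Cl2, −78 °C; then H2O work-up
Reagents that add atoms: none
Why: 1,2-Reduction of the enoate with iBu2AlH gives the allylic alcohol with the olefin geometry untouched, and it is done in fragment B because it would not spare the lactone of ring B later.

Union and precursor

Step 10
Reactants: 21 dienol; 13 vinyl iodide lactone
Product: 23 (4R,5R)-5-[(1Z,5E)-7-hydroxy-2-methyl-6-{[(triisopropylsilyl)oxy]methyl}hepta-1,5-dien-1-yl]-4-{[(triethylsilyl)oxy]methyl}oxolan-2-one, via bis-boron intermediate 22 (not isolated)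
Conditions: 21, 9-BBN (2.2 equiv), THF, 0 °C to rt; H2O; then 13, Pd(dppf)Cl2 (cat.), AsPh3 (cat.), Cs2CO3, DMF, rt
Reagents that add atoms: 9-borabicyclo[3.3.1]nonane, [H]B1C2CCCC1CCC2 (boron stays only in intermediate 22)
Why: Hydroboration and B-alkyl Suzuki–Miyaura coupling: 9-BBN first masks the hydroxyl as a borinate and then adds to the terminal, least hindered olefin of the diene to put boron on C3, and zerovalent palladium inserts into the C4–I bond and couples with retention, so the geometry of C4=C5 is kept.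

Step 11
Reactants: 23 coupled TES ether
Product: 24 (4R,5R)-4-(hydroxymethyl)-5-[(1Z,5E)-7-hydroxy-2-methyl-6-{[(triisopropylsilyl)oxy]methyl}hepta-1,5-dien-1-yl]oxolan-2-one
Conditions: PPTS (cat.), MeOH/CH2Cl2, 0 °C
Reagents that add atoms: none
Why: Acid-catalysed methanolysis of silyl ethers is governed by bulk at silicon, so the primary TES ether should leave long before the TIPS ether at C14.

Step 12
Reactants: 24 C8,C9-diol
Product: 25 (2R,3S)-2-[(1Z,5Z)-6-formyl-2-methyl-7-[(triisopropylsilyl)oxy]hepta-1,5-dien-1-yl]-5-oxooxolane-3-carbaldehyde (lactone dialdehyde: C8 aldehyde, C9 enal, C14 silyl ether)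
Conditions: TEMPO (cat.), PhI(OAc)2 (2.4 equiv), CH2Cl2, 0 °C to rt, dark
Reagents that add atoms: none
Why: Oxoammonium (TEMPO) oxidation with PhI(OAc)2 turns both primary alcohols into aldehydes under nearly neutral conditions, which should spare the epimerisable β-acyloxy C7–C8 unit and the isomerisable Z-enal, and 25 is used at once.

Step 13
Reactants: 25 lactone dialdehyde
Product: 26 ten-membered 8,9-diol, (6R,7R,8S,9S)-8,9-dihydroxy-14-(triisopropylsilyloxy)-13-norgermacra-1(10),4-dien-12,6-olide (H6/H7 trans, O8 cis to C11, O9 trans to O8)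
Conditions: TiCl3(DME)1.5, Zn–Cu couple, DME, reflux, 4 h; cool to 25 °C; 25 in DME by syringe pump (high dilution); aq. NaHCO3, 0 °C
Reagents that add atoms: none
Why: Low-valent titanium gives one electron to each carbonyl group and the two titanium-bound ketyls combine at carbon to a titanium pinacolate, which at 25 °C should survive until hydrolysis instead of being deoxygenated. The closest known reaction type is the McMurry-type pinacol macrocyclisation of dialdehydes, enal–aldehyde pairs included. Ring A closes as a ten-membered ring by a radical–radical combination that is exo at both C=O bonds (both oxygens stay outside the ring); slow addition at high dilution and the folding imposed by the two ring-cis olefins and the trans-lactone favour it over oligomerisation. C8 is controlled by C7: C9 should approach anti to the C7–C11 bond and over H7 (Felkin–Anh type), which places O8 cis to C11. C9 is controlled by the pinacolate: in rings of ten and more members the two C–O–Ti bonds prefer to lie anti, which gives the ring-trans (threo) diol. The step needs coupling at the carbonyl carbon C9 and not at C1, no loss of O14 and an intact ring B; the oxophilic metal held on O9, C14 kept as a non-conjugating TIPS ether with a poor leaving group, and the low temperature should secure this.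

From the ring to the target

Step 14
Reactants: 26 8,9-diol
Product: 27 8,9-bis(triethylsilyl) ether of 26
Conditions: Et3SiOTf (2.5 equiv), 2,6-lutidine, CH2Cl2, −78 to 0 °C
Reagents that add atoms: triethylsilyl triflate, CC[Si](CC)(CC)OS(=O)(=O)C(F)(F)F
Why: Silylation with the triflate protects both hindered secondary alcohols, which keeps acidic protons and an O8 alkoxide (translactonisation) out of the enolate chemistry of step 15.

Step 15
Reactants: 27 bis-TES ether
Product: 31 α-methylene lactone, 8,9-bis(triethylsilyloxy)-14-(triisopropylsilyloxy)germacra-1(10),4,11(13)-trien-12,6-olide, via lithium enolate 28 (not isolated), via Mannich base 29 (not isolated), via methiodide 30 (not isolated)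
Conditions: LiN(iPr)2, THF, −78 °C; CH2=NMe2+ I−, −78 °C to rt; MeI, CH2Cl2, rt; aq. NaHCO3, rt
Reagents that add atoms: Eschenmoser's salt, C=[N+](C)C.[I-] (C13 is kept); lithium diisopropylamide, [Li+].CC(C)[N-]C(C)C (lithium only in 28); iodomethane, CI (methyl only in 30)
Why: Lactone α-methylenation by the Mannich route: the lithium enolate at C11, the only enolisable position, is aminomethylated by Eschenmoser's salt (anti to C8, a centre of no consequence), and N-methylation followed by base-induced β-elimination of trimethylamine leaves C11=C13.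

Step 16
Reactants: 31 trisilyl ether
Product: 32 8,9,14-triol, (6R,7R,8S,9S)-8,9,14-trihydroxygermacra-1(10),4,11(13)-trien-12,6-olide
Conditions: HF·pyridine, pyridine, THF, 0 °C to rt
Reagents that add atoms: none
Why: Fluoride-driven desilylation in an acidic buffer removes all three silyl groups without base, so the α-methylene lactone and the 6,12-lactone should stay in place.

Step 17
Reactants: 32 triol
Product: 33 9,14-O-(di-tert-butylsilylene) derivative of 32 with free O8–H
Conditions: tBu2Si(OTf)2 (1.05 equiv), 2,6-lutidine, CH2Cl2, −40 to 0 °C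
Reagents that add atoms: di-tert-butylsilyl bis(triflate), CC(C)(C)[Si](OS(=O)(=O)C(F)(F)F)(OS(=O)(=O)C(F)(F)F)C(C)(C)C
Why: Cyclic silylene formation: the primary O14 should be silylated first and the second Si–O bond closes on O9 to a six-membered 1,3,2-dioxasilinane in preference to a seven-membered ring on O8, which leaves O8–H as the only free hydroxyl.

Step 18
Reactants: 34 (2E)-2-methylbut-2-en-1-ol
Product: 35 [(2R,3R)-2,3-dimethyloxiran-2-yl]methanol
Conditions: Ti(OiPr)4 (cat.), D-(−)-diethyl tartrate (cat.), tBuOOH, 4 Å molecular sieves, CH2Cl2, −20 °C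
Reagents that add atoms: tert-butyl hydroperoxide, CC(C)(C)OO
Why: Sharpless asymmetric epoxidation: with D-(−)-diethyl tartrate the E-allylic alcohol should be epoxidised on the face that gives the (2R,3R)-epoxy alcohol, and the syn oxygen transfer keeps the two methyl groups cis.

Step 19
Reactants: 35 epoxy alcohol
Product: 36 (2S,3R)-2,3-dimethyloxirane-2-carboxylic acid
Conditions: RuCl3 (cat.), NaIO4, MeCN/EtOAc/H2O, 0 °C to rt
Reagents that add atoms: sodium periodate, [Na+].[O-]I(=O)(=O)=O (oxygen, passed on through RuO4)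
Why: RuO4-catalysed oxidation takes primary epoxy alcohols to glycidic acids without touching the oxirane, and the letter at C2 changes to S only because the priorities change.

Step 20
Reactants: 33 silylene alcohol; 36 epoxy acid
Product: 38 8-O-[(2S,3R)-2,3-dimethyloxirane-2-carbonyl] derivative of 33, via mixed anhydride 37 (not isolated)
Conditions: 36, 2,4,6-Cl3C6H2COCl, Et3N, toluene, rt; then 33, DMAP, toluene, rt to 40 °C
Reagents that add atoms: 2,4,6-trichlorobenzoyl chloride, O=C(Cl)c1c(Cl)cc(Cl)cc1Cl (aroyl group stays only in intermediate 37)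
Why: Yamaguchi esterification: the aroyl carbonyl is shielded by two ortho chlorines, so DMAP should pass on the epoxy acyl group, which has no α-hydrogen to epimerise, to the only free hydroxyl, O8.

Step 21
Reactants: 38 silylene ester
Product: 39 9,14-diol 8-ester
Conditions: HF·pyridine, pyridine, THF, 0 °C
Reagents that add atoms: none
Why: Fluoride cleavage of the strained cyclic silylene is fast at 0 °C in buffered HF·pyridine, conditions that the electron-poor glycidic ester epoxide should tolerate.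

Step 22
Reactants: 39 9,14-diol
Product: 41 C14 carboxylic acid (9-OH free), via enal 40 (not isolated)
Conditions: TEMPO (cat.), PhI(OAc)2, CH2Cl2, rt; then NaClO2, NaH2PO4, 2-methylbut-2-ene, tBuOH/H2O, 0 °C
Reagents that add atoms: sodium chlorite, [Na+].[O-]Cl=O
Why: TEMPO oxidation selects the primary allylic alcohol over the hindered secondary O9–H, and Pinnick oxidation with a chlorine scavenger takes the enal to the acid without touching olefins, epoxide or methylene lactone.

Step 23
Reactants: 41 acid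
Product: 42 C14 methyl ester (9-OH free)
Conditions: MeI, KHCO3, DMF, rt
Reagents that add atoms: iodomethane, CI
Why: SN2 O-alkylation of the carboxylate under weak base avoids diazoalkanes, cyanide and methoxide, all of which would add to the α-methylene lactone.

Step 24
Reactants: 43 (4R)-4-benzyl-3-propanoyl-1,3-oxazolidin-2-one; 44 acetaldehyde
Product: 46 (4R)-4-benzyl-3-[(2R,3S)-3-hydroxy-2-methylbutanoyl]-1,3-oxazolidin-2-one, via boron enolate 45 (not isolated)
Conditions: Bu2BOTf, Et3N, CH2Cl2, 0 °C; 44, −78 to 0 °C; H2O2, MeOH, pH 7 buffer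
Reagents that add atoms: dibutylboryl triflate, CCCCB(CCCC)OS(=O)(=O)C(F)(F)F (boron stays only in intermediate 45)
Why: Evans syn aldol reaction: the Z-boron enolate adds through a chair transition state on the face remote from the benzyl group of the R auxiliary, which sets C2' (R) and C3' (S) as the syn pair.

Step 25
Reactants: 46 aldol adduct
Product: 47 (4R)-4-benzyl-3-{(2R,3S)-2-methyl-3-[(triethylsilyl)oxy]butanoyl}-1,3-oxazolidin-2-one
Conditions: Et3SiCl, imidazole, DMF, 0 °C to rt
Reagents that add atoms: chlorotriethylsilane, CC[Si](Cl)(CC)CC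
Why: Silylation of the secondary alcohol prevents self-acylation in step 27 and gives a group that leaves under the mildest fluoride conditions at the end.

Step 26
Reactants: 47 silylated imide
Product: 49 (2R,3S)-2-methyl-3-[(triethylsilyl)oxy]butanoic acid, via lithium peroxycarboxylate 48 (not isolated)
Conditions: LiOH, H2O2, THF/H2O, 0 °C; Na2SO3; dilute HCl to pH 4
Reagents that add atoms: hydrogen peroxide, OO (as LiOOH)
Why: Hydroperoxide cleavage of the N-acyloxazolidinone attacks the exocyclic carbonyl selectively and is too weakly basic to epimerise C2' or to eliminate the β-silyloxy group.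

Step 27
Reactants: 42 9-hydroxy methyl ester; 49 silyloxy acid
Product: 51 3'-O-triethylsilyl ether of the target, via mixed anhydride 50 (not isolated)
Conditions: 49, 2,4,6-Cl3C6H2COCl, Et3N, toluene, rt; then 42, DMAP, toluene, rt
Reagents that add atoms: 2,4,6-trichlorobenzoyl chloride, O=C(Cl)c1c(Cl)cc(Cl)cc1Cl (aroyl group stays only in intermediate 50)
Why: Yamaguchi esterification acylates the last free hydroxyl, O9, with retention at C9 since only the O–H bond is broken, and the hindered O8 ester next to it should not migrate.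

Step 28
Reactants: 51 silyl ether
Product: 52 target CNP0135583.2
Conditions: HF·pyridine, pyridine, THF, 0 °C
Reagents that add atoms: none
Why: Fluoride cleavage of a secondary TES ether in buffered medium is fast and should leave epoxide, three esters, methylene lactone and both olefins untouched.

Compound list

1 | but-2-yn-1-ol | CC#CCO | starting material
2 | sodium cyclic alkenylalanate (2,2-bis(2-methoxyethoxy)-3-methyl-2,5-dihydro-1,2-oxaluminol-2-uide) | CC1=CCO[Al-]1(OCCOC)OCCOC.[Na+] | intermediate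
3 | (2Z)-3-iodobut-2-en-1-ol | C/C(I)=C/CO | intermediate
4 | (2Z)-3-iodobut-2-enal | C/C(I)=C/C=O | intermediate
5 | (4S)-4-benzyl-1,3-oxazolidin-2-one | O=C1OC[C@H](Cc2ccccc2)N1 | starting material
6 | methyl 4-chloro-4-oxobutanoate | COC(=O)CCC(=O)Cl | starting material
7 | lithium salt of 5 | [Li+].O=C1OC[C@H](Cc2ccccc2)[N-]1 | intermediate
8 | methyl 4-[(4S)-4-benzyl-2-oxo-1,3-oxazolidin-3-yl]-4-oxobutanoate | COC(=O)CCC(=O)N1C(=O)OC[C@@H]1Cc1ccccc1 | intermediate
9 | Z-dibutylboron enolate of 8 | COC(=O)C/C=C(/N1C(=O)OC[C@@H]1Cc1ccccc1)OB(CCCC)CCCC | intermediate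
10 | methyl (3S,4S,5Z)-3-{[(4S)-4-benzyl-2-oxo-1,3-oxazolidin-3-yl]carbonyl}-4-hydroxy-6-iodohept-5-enoate | COC(=O)C[C@H](C(=O)N1C(=O)OC[C@@H]1Cc1ccccc1)[C@H](O)/C=C(/C)I | intermediate
11 | (4S)-4-benzyl-3-{[(2S,3S)-2-[(1Z)-2-iodoprop-1-en-1-yl]-5-oxooxolan-3-yl]carbonyl}-1,3-oxazolidin-2-one | O=C(N1C(=O)OC[C@@H]1Cc1ccccc1)[C@H]2CC(=O)O[C@@H]2/C=C(/C)I | intermediate
12 | (4R,5S)-4-(hydroxymethyl)-5-[(1Z)-2-iodoprop-1-en-1-yl]oxolan-2-one | OC[C@H]1CC(=O)O[C@@H]1/C=C(/C)I | intermediate
13 | (4R,5S)-5-[(1Z)-2-iodoprop-1-en-1-yl]-4-{[(triethylsilyl)oxy]methyl}oxolan-2-one | CC[Si](CC)(CC)OC[C@H]1CC(=O)O[C@@H]1/C=C(/C)I | intermediate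
14 | methyl 2-[bis(2,2,2-trifluoroethoxy)phosphoryl]acetate | COC(=O)CP(=O)(OCC(F)(F)F)OCC(F)(F)F | starting material
15 | (triisopropylsiloxy)methyl chloride | ClCO[Si](C(C)C)(C(C)C)C(C)C | starting material
16 | sodium salt of 14 | [Na+].COC(=O)[CH-]P(=O)(OCC(F)(F)F)OCC(F)(F)F | intermediate
17 | methyl 2-[bis(2,2,2-trifluoroethoxy)phosphoryl]-3-[(triisopropylsilyl)oxy]propanoate (racemic) | COC(=O)C(CO[Si](C(C)C)(C(C)C)C(C)C)P(=O)(OCC(F)(F)F)OCC(F)(F)F | intermediate
18 | acrolein | C=CC=O | starting material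
19 | potassium salt of 17 | [K+].COC(=O)[C-](CO[Si](C(C)C)(C(C)C)C(C)C)P(=O)(OCC(F)(F)F)OCC(F)(F)F | intermediate
20 | methyl (2Z)-2-{[(triisopropylsilyl)oxy]methyl}penta-2,4-dienoate | C=C/C=C(/CO[Si](C(C)C)(C(C)C)C(C)C)C(=O)OC | intermediate
21 | (2E)-2-{[(triisopropylsilyl)oxy]methyl}penta-2,4-dien-1-ol | C=C/C=C(/CO[Si](C(C)C)(C(C)C)C(C)C)CO | intermediate
22 | C3-(9-BBN) alkylborane of 21 with O9 as 9-BBN borinate | C(CB1C2CCCC1CCC2)/C=C(/CO[Si](C(C)C)(C(C)C)C(C)C)COB1C2CCCC1CCC2 | intermediate
23 | (4R,5R)-5-[(1Z,5E)-7-hydroxy-2-methyl-6-{[(triisopropylsilyl)oxy]methyl}hepta-1,5-dien-1-yl]-4-{[(triethylsilyl)oxy]methyl}oxolan-2-one | CC[Si](CC)(CC)OC[C@H]1CC(=O)O[C@@H]1/C=C(/C)CC/C=C(/CO[Si](C(C)C)(C(C)C)C(C)C)CO | intermediate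
24 | (4R,5R)-4-(hydroxymethyl)-5-[(1Z,5E)-7-hydroxy-2-methyl-6-{[(triisopropylsilyl)oxy]methyl}hepta-1,5-dien-1-yl]oxolan-2-one | OC[C@H]1CC(=O)O[C@@H]1/C=C(/C)CC/C=C(/CO[Si](C(C)C)(C(C)C)C(C)C)CO | intermediate
25 | (2R,3S)-2-[(1Z,5Z)-6-formyl-2-methyl-7-[(triisopropylsilyl)oxy]hepta-1,5-dien-1-yl]-5-oxooxolane-3-carbaldehyde | O=C[C@H]1CC(=O)O[C@@H]1/C=C(/C)CC/C=C(/CO[Si](C(C)C)(C(C)C)C(C)C)C=O | intermediate
26 | (6R,7R,8S,9S)-8,9-dihydroxy-14-(triisopropylsilyloxy)-13-norgermacra-1(10),4-dien-12,6-olide | C1C(=O)O[C@@H]2/C=C(/C)CC/C=C(/CO[Si](C(C)C)(C(C)C)C(C)C)[C@H](O)[C@@H](O)[C@@H]12 | intermediate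
27 | 8,9-bis(triethylsilyl) ether of 26 | C1C(=O)O[C@@H]2/C=C(/C)CC/C=C(/CO[Si](C(C)C)(C(C)C)C(C)C)[C@H](O[Si](CC)(CC)CC)[C@@H](O[Si](CC)(CC)CC)[C@@H]12 | intermediate
28 | lithium enolate (C11=C12) of 27 | C1=C([O-])O[C@@H]2/C=C(/C)CC/C=C(/CO[Si](C(C)C)(C(C)C)C(C)C)[C@H](O[Si](CC)(CC)CC)[C@@H](O[Si](CC)(CC)CC)[C@@H]12.[Li+] | intermediate
29 | (11R)-11-[(dimethylamino)methyl] derivative of 27 (CH2NMe2 trans to C8) | CN(C)C[C@@H]1C(=O)O[C@@H]2/C=C(/C)CC/C=C(/CO[Si](C(C)C)(C(C)C)C(C)C)[C@H](O[Si](CC)(CC)CC)[C@@H](O[Si](CC)(CC)CC)[C@@H]12 | intermediate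
30 | trimethylammonium iodide of 29 | C[N+](C)(C)C[C@@H]1C(=O)O[C@@H]2/C=C(/C)CC/C=C(/CO[Si](C(C)C)(C(C)C)C(C)C)[C@H](O[Si](CC)(CC)CC)[C@@H](O[Si](CC)(CC)CC)[C@@H]12.[I-] | intermediate
31 | 8,9-bis(triethylsilyloxy)-14-(triisopropylsilyloxy)germacra-1(10),4,11(13)-trien-12,6-olide | C=C1C(=O)O[C@@H]2/C=C(/C)CC/C=C(/CO[Si](C(C)C)(C(C)C)C(C)C)[C@H](O[Si](CC)(CC)CC)[C@@H](O[Si](CC)(CC)CC)[C@@H]12 | intermediate
32 | (6R,7R,8S,9S)-8,9,14-trihydroxygermacra-1(10),4,11(13)-trien-12,6-olide | C=C1C(=O)O[C@@H]2/C=C(/C)CC/C=C(/CO)[C@H](O)[C@@H](O)[C@@H]12 | intermediate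
33 | 9,14-O-(di-tert-butylsilylene) derivative of 32, O8–H free | C=C1C(=O)O[C@@H]2/C=C(/C)CC/C=C3/CO[Si](C(C)(C)C)(C(C)(C)C)O[C@@H]3[C@@H](O)[C@@H]12 | intermediate
34 | (2E)-2-methylbut-2-en-1-ol | C/C=C(/CO)C | starting material
35 | [(2R,3R)-2,3-dimethyloxiran-2-yl]methanol | OC[C@@]1(C)O[C@@H]1C | intermediate
36 | (2S,3R)-2,3-dimethyloxirane-2-carboxylic acid | OC(=O)[C@@]1(C)O[C@@H]1C | intermediate
37 | mixed anhydride of 36 and 2,4,6-trichlorobenzoic acid | O=C(OC(=O)c1c(Cl)cc(Cl)cc1Cl)[C@@]2(C)O[C@@H]2C | intermediate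
38 | 8-O-[(2S,3R)-2,3-dimethyloxirane-2-carbonyl] derivative of 33 | C=C1C(=O)O[C@@H]2/C=C(/C)CC/C=C3/CO[Si](C(C)(C)C)(C(C)(C)C)O[C@@H]3[C@@H](OC(=O)[C@@]4(C)O[C@@H]4C)[C@@H]12 | intermediate
39 | 8-O-epoxyacyl-9,14-dihydroxygermacra-1(10),4,11(13)-trien-12,6-olide | C=C1C(=O)O[C@@H]2/C=C(/C)CC/C=C(/CO)[C@H](O)[C@@H](OC(=O)[C@@]3(C)O[C@@H]3C)[C@@H]12 | intermediate
40 | C14 aldehyde of 39 | C=C1C(=O)O[C@@H]2/C=C(/C)CC/C=C(/C=O)[C@H](O)[C@@H](OC(=O)[C@@]3(C)O[C@@H]3C)[C@@H]12 | intermediate
41 | C14 carboxylic acid of 39 | C=C1C(=O)O[C@@H]2/C=C(/C)CC/C=C(/C(=O)O)[C@H](O)[C@@H](OC(=O)[C@@]3(C)O[C@@H]3C)[C@@H]12 | intermediate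
42 | C14 methyl ester, 9-OH free | C=C1C(=O)O[C@@H]2/C=C(/C)CC/C=C(/C(=O)OC)[C@H](O)[C@@H](OC(=O)[C@@]3(C)O[C@@H]3C)[C@@H]12 | intermediate
43 | (4R)-4-benzyl-3-propanoyl-1,3-oxazolidin-2-one | CCC(=O)N1C(=O)OC[C@H]1Cc1ccccc1 | starting material
44 | acetaldehyde | CC=O | starting material
45 | Z-dibutylboron enolate of 43 | C/C=C(/N1C(=O)OC[C@H]1Cc1ccccc1)OB(CCCC)CCCC | intermediate
46 | (4R)-4-benzyl-3-[(2R,3S)-3-hydroxy-2-methylbutanoyl]-1,3-oxazolidin-2-one | O=C([C@H](C)[C@H](C)O)N1C(=O)OC[C@H]1Cc1ccccc1 | intermediate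
47 | (4R)-4-benzyl-3-{(2R,3S)-2-methyl-3-[(triethylsilyl)oxy]butanoyl}-1,3-oxazolidin-2-one | O=C([C@H](C)[C@H](C)O[Si](CC)(CC)CC)N1C(=O)OC[C@H]1Cc1ccccc1 | intermediate
48 | lithium (2R,3S)-2-methyl-3-[(triethylsilyl)oxy]butaneperoxoate | [Li+].[O-]OC(=O)[C@H](C)[C@H](C)O[Si](CC)(CC)CC | intermediate
49 | (2R,3S)-2-methyl-3-[(triethylsilyl)oxy]butanoic acid | OC(=O)[C@H](C)[C@H](C)O[Si](CC)(CC)CC | intermediate
50 | mixed anhydride of 49 and 2,4,6-trichlorobenzoic acid | O=C(OC(=O)c1c(Cl)cc(Cl)cc1Cl)[C@H](C)[C@H](C)O[Si](CC)(CC)CC | intermediate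
51 | 3'-O-triethylsilyl ether of the target | C=C1C(=O)O[C@@H]2/C=C(/C)CC/C=C(/C(=O)OC)[C@H](OC(=O)[C@H](C)[C@H](C)O[Si](CC)(CC)CC)[C@@H](OC(=O)[C@@]3(C)O[C@@H]3C)[C@@H]12 | intermediate
52 | CNP0135583.2, (6R,7S,8S,9S) with 8-O-(2S,3R)-epoxyacyl and 9-O-(2R,3S)-hydroxyacyl groups | C=C1C(=O)O[C@@H]2/C=C(/C)CC/C=C(/C(=O)OC)[C@H](OC(=O)[C@H](C)[C@H](C)O)[C@@H](OC(=O)[C@@]3(C)O[C@@H]3C)[C@@H]12 | target

Total step count: 28. Longest linear sequence: 19 steps (1, 2, 4–6, 10–17, 20–23, 27, 28).

Steps most likely to fail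

Step 13. The two ketyls may pair without a clear preference at C9, so that threo selectivity is lost. Long contact with titanium alkoxides may also start deoxygenation or acyl migration from O6 to O8. The fallback takes the control of C9 away from the C–C bond formation. Setting out from 25, the coupling is stopped early. The diol mixture, 26 together with the 9-epimeric diol F1, is oxidised with MnO2, which attacks only the allylic C9 carbinol and funnels both isomers into the 8-hydroxy-9-enone F2. Hydroxyl-directed reduction with Me4NBH(OAc)3 in MeCN/AcOH at −20 °C (Evans–Saksena type) binds boron to O8 and delivers hydride to C9 from the O8 face. O9 is thereby pushed to the opposite face, and the route is rejoined at 26.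

Step 8. The phosphonate anion may lose silanolate by E1cB elimination before it meets the aldehyde, acrolein may suffer conjugate addition, or the bulky α-substituent may erode the Z preference. The fallback builds the trisubstituted olefin by stereospecific alkyne chemistry.
- Setting out from acrolein 18, Corey–Fuchs homologation (CBr4, PPh3) gives 1,1-dibromobuta-1,3-diene F3, and n-BuLi followed by paraformaldehyde gives pent-4-en-2-yn-1-ol F4.
- Hydroxyl-directed ruthenium-catalysed trans-hydrostannation (Bu3SnH, [Cp*RuCl]4) places tin on the carbon next to the carbinol and hydrogen trans to it, giving (2Z)-2-(tributylstannyl)penta-2,4-dien-1-ol F5.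
- The hydroxyl of F5 (O14) is silylated with iPr3SiCl and imidazole to the silylated stannane F6.
- Tin–lithium exchange (n-BuLi, −78 °C) and trapping with paraformaldehyde, both with retention, put C9 cis to the vinyl chain and return to 21.

Step 27. Acylation of the hindered O9–H, which is hydrogen-bonded to the C14 ester, may be slow. In that case the activated acid can lose silanol by β-elimination or epimerise at C2', or the O8 acyl group can begin to migrate. The fallback reverses the order of acylation and C14 oxidation.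
- Setting out from 39, the primary O14 is silylated selectively (Et3SiCl, imidazole, −20 °C) to the 14-O-triethylsilyl ether F7.
- The more nucleophilic O9–H of F7 is acylated with mixed anhydride 50 and DMAP to the bis-silyl diester F8.
- HF·pyridine removes both TES groups to give the 14,3'-diol F9.
- TEMPO/PhI(OAc)2 oxidises only the primary allylic alcohol to the enal F10, and Pinnick oxidation gives the acid F11.
- MeI/KHCO3 in DMF rejoins the route at 52.

Further compounds

F1 | step 13 | 9-epimer of 26 (O8 and O9 ring-cis) | C1C(=O)O[C@@H]2/C=C(/C)CC/C=C(/CO[Si](C(C)C)(C(C)C)C(C)C)[C@@H](O)[C@@H](O)[C@@H]12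
F2 | step 13 | 8-hydroxy-9-oxo-14-(triisopropylsilyloxy)-13-norgermacra-1(10),4-dien-12,6-olide | C1C(=O)O[C@@H]2/C=C(/C)CC/C=C(/CO[Si](C(C)C)(C(C)C)C(C)C)C(=O)[C@@H](O)[C@@H]12
F3 | step 8 | 1,1-dibromobuta-1,3-diene | C=CC=C(Br)Br
F4 | step 8 | pent-4-en-2-yn-1-ol | C=CC#CCO
F5 | step 8 | (2Z)-2-(tributylstannyl)penta-2,4-dien-1-ol | C=C/C=C(/CO)[Sn](CCCC)(CCCC)CCCC
F6 | step 8 | triisopropyl{[(2Z)-2-(tributylstannyl)penta-2,4-dien-1-yl]oxy}silane | C=C/C=C(/CO[Si](C(C)C)(C(C)C)C(C)C)[Sn](CCCC)(CCCC)CCCC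
F7 | step 27 | 14-O-triethylsilyl ether of 39 | C=C1C(=O)O[C@@H]2/C=C(/C)CC/C=C(/CO[Si](CC)(CC)CC)[C@H](O)[C@@H](OC(=O)[C@@]3(C)O[C@@H]3C)[C@@H]12
F8 | step 27 | 9-O-[(2R,3S)-2-methyl-3-(triethylsilyloxy)butanoyl] derivative of F7 | C=C1C(=O)O[C@@H]2/C=C(/C)CC/C=C(/CO[Si](CC)(CC)CC)[C@H](OC(=O)[C@H](C)[C@H](C)O[Si](CC)(CC)CC)[C@@H](OC(=O)[C@@]3(C)O[C@@H]3C)[C@@H]12
F9 | step 27 | 14,3'-diol diester | C=C1C(=O)O[C@@H]2/C=C(/C)CC/C=C(/CO)[C@H](OC(=O)[C@H](C)[C@H](C)O)[C@@H](OC(=O)[C@@]3(C)O[C@@H]3C)[C@@H]12
F10 | step 27 | C14 aldehyde of F9 | C=C1C(=O)O[C@@H]2/C=C(/C)CC/C=C(/C=O)[C@H](OC(=O)[C@H](C)[C@H](C)O)[C@@H](OC(=O)[C@@]3(C)O[C@@H]3C)[C@@H]12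
F11 | step 27 | C14 carboxylic acid of F9 | C=C1C(=O)O[C@@H]2/C=C(/C)CC/C=C(/C(=O)O)[C@H](OC(=O)[C@H](C)[C@H](C)O)[C@@H](OC(=O)[C@@]3(C)O[C@@H]3C)[C@@H]12
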